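## Retrosynthetic overview
1. Target ⇒ its primary silyl ether. The trans C4‑benzoate/C5‑OH pair comes from anti (SN2) opening of a vinyl oxirane at its allylic carbon by benzoate, and the C1‑benzoate from acylation of an allylic alcohol. One benzoic anhydride supplies both benzoates.
2. Allylic C1‑OH plus C2=C3 ⇒ Wharton transposition of an α,β‑epoxy ketone. This removes the ketone oxygen and keeps the C1–O bond.
3. Both oxiranes ⇒ one catalyst‑controlled double Weitz–Scheffer epoxidation of an achiral cross‑conjugated p‑quinol. Two rings, four stereocentres and the absolute configuration are set in one operation.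
4. p‑Quinol ⇒ oxidative dearomatisation of O‑silylated 4‑hydroxybenzyl alcohol, so all seven skeletal carbons are bought.
5. Ring order: the carbocycle is the arene of the starting material, and the two oxiranes form together. The oxirane syn to the tertiary OH is opened first (Wharton), the anti one last (benzoate).

Assumption: of the two commercial pseudoenantiomeric amines (9‑amino‑9‑deoxy‑epi‑quinine, 9‑amino‑9‑deoxy‑epi‑quinidine), the one that turns 2‑cyclohexenone into (2R,3R)‑2,3‑epoxycyclohexanone is meant below; a test run on that ketone identifies it.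

## Route

Step 1
Reactants: 1 4‑hydroxybenzyl alcohol
Product: 2 4‑{[(tert‑butyldimethylsilyl)oxy]methyl}phenol
Conditions: TBSCl (1.05 equiv), imidazole (2.2 equiv), DMF, 0 °C
Reagents that add atoms: tert‑butyldimethylsilyl chloride, CC(C)(C)[Si](C)(C)Cl
Why: Silylation with an imidazole‑activated silyl chloride takes the aliphatic primary OH faster than the less nucleophilic neutral phenol at 0 °C with one equivalent of reagent, and no stereocentre is formed.

Step 2
Reactants: 2 4‑{[(tert‑butyldimethylsilyl)oxy]methyl}phenol
Product: 3 4‑hydroxy‑4‑{[(tert‑butyldimethylsilyl)oxy]methyl}cyclohexa‑2,5‑dien‑1‑one (achiral p‑quinol)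
Conditions: PhI(OAc)2 (1.1 equiv), MeCN–H2O 4:1, 0 °C
Reagents that add atoms: water, O
Why: Oxidative phenol dearomatisation by the trivalent iodine reagent lets water attack the para carbon of the aryloxy‑iodane, giving a p‑quinol that has a mirror plane (no stereocentre), while the silyl ether blocks loss of formaldehyde from the quaternary carbon.

Step 3
Reactants: 3 4‑hydroxy‑4‑{[(tert‑butyldimethylsilyl)oxy]methyl}cyclohexa‑2,5‑dien‑1‑one
Product: 5 (2R,3S,5S,6R)‑2,3:5,6‑diepoxy‑4‑hydroxy‑4‑{[(tert‑butyldimethylsilyl)oxy]methyl}cyclohexan‑1‑one (anti‑bis‑epoxide; oxiranes on opposite ring faces), via syn‑monoepoxide 4 (not isolated)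
Conditions: 9‑amino‑9‑deoxy‑epi‑cinchona amine (20 mol %, see assumption), CF3CO2H (40 mol %), 50% aq. H2O2 (4 equiv), 1,4‑dioxane, 35 °C, 48 h
Reagents that add atoms: hydrogen peroxide, OO
Why: Proposed new method: the primary amine forms the cross‑conjugated iminium ion, H2O2 held by the protonated quinuclidine adds to a β‑carbon and the enamine closes the oxirane (Weitz–Scheffer epoxidation under iminium/enamine catalysis), then the same cycle runs on the remaining enone; because the two enone halves of 3 are mirror images and the catalyst imposes the same absolute sense (α‑carbon R) on each, the second oxirane must land on the opposite ring face, so either order of events converges on the single anti‑bis‑epoxide 5 (its carbinol carbon is not stereogenic because of the pseudo‑twofold axis), while errors are drained into achiral, separable cis‑bis‑epoxides (Horeau‑type ee amplification); the closest known reaction type is the cinchona primary amine salt/H2O2 epoxidation of 2‑cyclohexenones, 4,4‑disubstituted ones included, and what is new is the double use on a cyclohexadienone and the need for one attack anti to the OH.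

Step 4
Reactants: 5 anti‑bis‑epoxide
Product: 7 (1S,2S,3S,6S)‑2‑{[(tert‑butyldimethylsilyl)oxy]methyl}‑7‑oxabicyclo[4.1.0]hept‑4‑ene‑2,3‑diol (cis‑diol; oxirane on the face opposite to both OH groups), via hydrazone 6 (not isolated)
Conditions: N2H4 (1 M in THF, 1.5 equiv), THF, 0 °C to rt, no added acid
Reagents that add atoms: none
Why: Wharton transposition, in which hydrazone 6 tautomerises to a vinyl diazene with cleavage of an α‑C–O bond and loses N2; in aprotic medium only the oxirane syn to the tertiary OH is activated by an internal O–H···O hydrogen bond (the silyl ether is no donor), so that one opens, its β‑C–O bond is untouched, the new allylic OH is therefore cis to the tertiary OH, and the carbinol carbon becomes stereogenic in the required sense.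

Step 5
Reactants: 7 epoxy cis‑diol; 8 benzoic anhydride
Product: 10 (1S,4R,5S,6R)‑6‑{[(tert‑butyldimethylsilyl)oxy]methyl}‑5,6‑dihydroxycyclohex‑2‑ene‑1,4‑diyl dibenzoate, via allylic benzoate 9 (not isolated)
Conditions: 8 (1.1 equiv), iPr2NEt (1.2 equiv), DMAP (5 mol %), MeCN, 0 °C to rt, 2 h; then 50 °C, 16 h
Reagents that add atoms: benzoic anhydride (8), O=C(OC(=O)c1ccccc1)c1ccccc1
Why: DMAP‑catalysed acylation takes the only secondary OH (the tertiary one is inert) and releases one equivalent of benzoate, which as its ammonium salt opens the vinyl oxirane by SN2 attack at the allylic carbon (the other oxirane carbon is neopentyl‑like) anti to the oxirane oxygen, so inversion there gives the (4R)‑benzoate trans to the retained (5S)‑OH.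

Step 6
Reactants: 10 silyl‑protected dibenzoate
Product: 11 (1S,4R,5S,6R)‑5,6‑dihydroxy‑6‑(hydroxymethyl)cyclohex‑2‑ene‑1,4‑diyl dibenzoate (target)
Conditions: HF·pyridine, THF–pyridine, 0 °C to rt
Reagents that add atoms: none
Why: Fluoride‑driven desilylation under acidic, non‑basic conditions leaves the esters, the alkene and all four stereocentres untouched and avoids benzoyl migration to the freed primary OH.

## Compound list
1 | 4‑hydroxybenzyl alcohol | OCc1ccc(O)cc1 | starting material
2 | 4‑{[(tert‑butyldimethylsilyl)oxy]methyl}phenol | CC(C)(C)[Si](C)(C)OCc1ccc(O)cc1 | intermediate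
3 | 4‑hydroxy‑4‑{[(tert‑butyldimethylsilyl)oxy]methyl}cyclohexa‑2,5‑dien‑1‑one | O=C1C=CC(O)(CO[Si](C)(C)C(C)(C)C)C=C1 | intermediate
4 | (2R,3S,4S)‑2,3‑epoxy‑4‑hydroxy‑4‑{[(tert‑butyldimethylsilyl)oxy]methyl}cyclohex‑5‑en‑1‑one (oxirane syn to OH) | O=C1[C@@H]2O[C@@H]2[C@@](O)(CO[Si](C)(C)C(C)(C)C)C=C1 | intermediate
5 | (2R,3S,5S,6R)‑2,3:5,6‑diepoxy‑4‑hydroxy‑4‑{[(tert‑butyldimethylsilyl)oxy]methyl}cyclohexan‑1‑one (anti; C4 not stereogenic) | O=C1[C@@H]2O[C@@H]2C(O)(CO[Si](C)(C)C(C)(C)C)[C@H]3O[C@H]31 | intermediate
6 | hydrazone of 5 (C=N geometry not fixed) | NN=C1[C@@H]2O[C@@H]2C(O)(CO[Si](C)(C)C(C)(C)C)[C@H]3O[C@H]31 | intermediate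
7 | (1S,2S,3S,6S)‑2‑{[(tert‑butyldimethylsilyl)oxy]methyl}‑7‑oxabicyclo[4.1.0]hept‑4‑ene‑2,3‑diol | O[C@H]1C=C[C@@H]2O[C@@H]2[C@]1(O)CO[Si](C)(C)C(C)(C)C | intermediate
8 | benzoic anhydride | O=C(OC(=O)c1ccccc1)c1ccccc1 | starting material
9 | (1S,2S,3S,6S)‑2‑hydroxy‑2‑{[(tert‑butyldimethylsilyl)oxy]methyl}‑7‑oxabicyclo[4.1.0]hept‑4‑en‑3‑yl benzoate | O=C(O[C@H]1C=C[C@@H]2O[C@@H]2[C@]1(O)CO[Si](C)(C)C(C)(C)C)c1ccccc1 | intermediate
10 | (1S,4R,5S,6R)‑6‑{[(tert‑butyldimethylsilyl)oxy]methyl}‑5,6‑dihydroxycyclohex‑2‑ene‑1,4‑diyl dibenzoate | O=C(O[C@H]1C=C[C@@H](OC(=O)c2ccccc2)[C@H](O)[C@]1(O)CO[Si](C)(C)C(C)(C)C)c1ccccc1 | intermediate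
11 | (1S,4R,5S,6R)‑5,6‑dihydroxy‑6‑(hydroxymethyl)cyclohex‑2‑ene‑1,4‑diyl dibenzoate | O=C(O[C@H]1C=C[C@@H](OC(=O)c2ccccc2)[C@H](O)[C@]1(O)CO)c1ccccc1 | target

## Step count and weak points
Total steps: 6. Longest linear sequence: 6 (1 to 11).

**Step 3 (double epoxidation).**
- Risk: 4‑oxygenated cyclohexadienones usually prefer attack syn to oxygen. That bias may beat the catalyst in the second epoxidation and give the meso syn,syn‑bis‑epoxide. Iminium formation from a dienone may also be slow.
- Fallback, from 3 back to 5: mask one enone so that molecular shape, not the catalyst alone, chooses the face. Cyclopentadiene adds to 3 (toluene, rt) on the OH‑bearing face and gives the racemic endo cyclopentadiene adduct F1. Its remaining enone can only be reached from the convex face, which is the face anti to the OH. With the same amine salt and H2O2, only the enantiomer drawn is matched (kinetic resolution), and it gives the epoxy adduct F2. The unreacted enantiomer is cracked back to achiral 3 and recycled. Cycloreversion of F2 (flash vacuum pyrolysis, about 450 °C) releases the anti‑monoepoxide F3. Its last enone is then epoxidised syn to the OH, which is matched for both substrate and catalyst, to give 5.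

**Step 4 (which oxirane the Wharton reaction opens).**
- Risk: the two oxiranes differ only in their relation to the carbinol substituents, so the hydrogen‑bond bias may be modest.
- Fallback, from 5 back to 10: use the other isomer instead of discarding it. Opening of the oxirane anti to the OH gives the isomeric vinyl oxirane F4, the carbinol epimer of 7. The zerovalent palladium complex Pd(PPh3)4 and benzoic acid in THF ionise it with inversion. Benzoate then attacks the distal allyl terminus with a second inversion (cis‑1,4‑addition). This gives the monobenzoate triol F5, which already has the C1, C4, C5 and C6 configuration of the target. Selective benzoylation of its allylic OH through the stannylene acetal of the cis C1/C6 diol (Bu2SnO, then BzCl) gives 10, so both Wharton isomers reach 10.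

**Step 5 (one‑pot acylation and oxirane opening).**
- Risk: the opening by one equivalent of ammonium benzoate may be sluggish, may go partly by 1,4‑attack, or may be followed by over‑acylation.
- Fallback, from 7 back to 10: separate C–O bond formation from acylation. Water acts as the nucleophile (water–dioxane, pH 7 buffer, 60 °C) and opens the vinyl oxirane anti at the allylic carbon to the tetraol F6. The two allylic secondary OH groups are then benzoylated together (BzCl 2.1 equiv, pyridine, CH2Cl2, −40 °C). The C5‑OH, flanked by the quaternary carbon, and the tertiary OH stay free.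

## Further compounds
F1 | step 3 | endo cyclopentadiene adduct of 3 (diene added to one enone C=C on the OH‑bearing face; productive enantiomer drawn) | O=C1C=C[C@](O)(CO[Si](C)(C)C(C)(C)C)[C@H]2[C@H]3C=C[C@H](C3)[C@@H]12
F2 | step 3 | epoxy adduct (oxirane on the convex face, anti to OH) | O=C1[C@@H]2O[C@@H]2[C@](O)(CO[Si](C)(C)C(C)(C)C)[C@H]3[C@H]4C=C[C@H](C4)[C@@H]13
F3 | step 3 | (2R,3S,4R)‑2,3‑epoxy‑4‑hydroxy‑4‑{[(tert‑butyldimethylsilyl)oxy]methyl}cyclohex‑5‑en‑1‑one (oxirane anti to OH) | O=C1[C@@H]2O[C@@H]2[C@](O)(CO[Si](C)(C)C(C)(C)C)C=C1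
F4 | step 4 | (1S,2R,3S,6S)‑2‑{[(tert‑butyldimethylsilyl)oxy]methyl}‑7‑oxabicyclo[4.1.0]hept‑4‑ene‑2,3‑diol | O[C@H]1C=C[C@@H]2O[C@@H]2[C@@]1(O)CO[Si](C)(C)C(C)(C)C
F5 | step 4 | (1R,4S,5S,6S)‑5‑{[(tert‑butyldimethylsilyl)oxy]methyl}‑4,5,6‑trihydroxycyclohex‑2‑en‑1‑yl benzoate | O[C@H]1C=C[C@@H](OC(=O)c2ccccc2)[C@H](O)[C@]1(O)CO[Si](C)(C)C(C)(C)C
F6 | step 5 | (1S,2S,3S,4R)‑2‑{[(tert‑butyldimethylsilyl)oxy]methyl}cyclohex‑5‑ene‑1,2,3,4‑tetrol | O[C@H]1C=C[C@@H](O)[C@H](O)[C@]1(O)CO[Si](C)(C)C(C)(C)C
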